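**Retrosynthetic overview**
1. Ludongnin A ⇐ 15‑ol 25 ⇐ oxidative C6–C7 scission of the 6‑oxo‑7,20‑hemiketal ent‑kaurene 23. Both lactone rings close in this one operation, as proposed for 7,20‑epoxy‑ent‑kauranes → spirolactones.
2. ent‑Kaurene 22 ⇐ ring D by vinyl‑radical closure (C16→C13). The C8 quaternary centre comes from reductive alkylation of aryl ketone 16 (ring C is bought as an arene).
3. Tricycle 10 ⇐ cyclase‑like A/B bicyclisation (bonds C4–C5, then C10–C9). It is run as an MHAT radical cascade on dihydropyranone 9, which already holds the C7–O–C20 bridge.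
4. 9 ⇐ catalytic asymmetric vinylogous aldol–lactonisation, the only external source of chirality, from methyl crotonate, 5‑chloropentyne and an anisaldehyde.
5. Ring order: lactone bridge → A → B → (C dearomatised) → D → δ‑ and γ‑lactone.

Assumption: locants and α/β follow ent‑kaurane/ent‑podocarpane numbering as usually drawn, and the 7‑oxo‑20‑ols 19–23 are written as their 7α,20‑epoxy‑7β‑ol hemiketals.

**Step 1**
Reactants: 1 5‑chloropent‑1‑yne
Product: 3 2‑(5‑chloropent‑1‑en‑2‑yl)‑4,4,5,5‑tetramethyl‑1,3,2‑dioxaborolane, via (5‑chloropent‑1‑en‑2‑yl)diisobutylalane 2 (not isolated)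
Conditions: DIBAL‑H, Ni(dppp)Cl2 (3 mol %), THF, 0→22 °C; then MeOBpin, 0→80 °C
Reagents that add atoms: 2‑methoxy‑4,4,5,5‑tetramethyl‑1,3,2‑dioxaborolane COB1OC(C)(C)C(C)(C)O1
Why: Ni(dppp)‑catalysed hydroalumination of a terminal alkyl alkyne is α‑(Markovnikov) selective, and the internal alkenylalane transmetalates to boron, so the 1,1‑disubstituted alkenyl boronate forms without touching the alkyl chloride (hydroalumination/borylation).

**Step 2**
Reactants: 3 2‑(5‑chloropent‑1‑en‑2‑yl) pinacol boronate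
Product: 4 2‑(5‑iodopent‑1‑en‑2‑yl)‑4,4,5,5‑tetramethyl‑1,3,2‑dioxaborolane
Conditions: NaI, acetone, reflux
Reagents that add atoms: sodium iodide [Na+].[I-]
Why: Finkelstein exchange, driven by precipitation of NaCl, gives the primary iodide needed for clean enolate alkylation.

**Step 3**
Reactants: 4 iodide; 5 methyl (E)‑but‑2‑enoate
Product: 7 methyl 2‑ethenyl‑6‑(pinacolboryl)hept‑6‑enoate (racemic at C2), via lithium dienolate of methyl crotonate 6 (not isolated)
Conditions: LDA, THF–DMPU, −78 °C; then 4, −78→0 °C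
Reagents that add atoms: none
Why: Deconjugative alkylation of the crotonate dienolate occurs at the α‑carbon and gives the β,γ‑unsaturated ester, whose racemic stereocentre is erased on enolisation in the next step.

**Step 4**
Reactants: 7 β,γ‑unsaturated ester; 8 2‑chloro‑5‑methoxybenzaldehyde
Product: 9 (6R)‑6‑(2‑chloro‑5‑methoxyphenyl)‑3‑[4‑(pinacolboryl)pent‑4‑en‑1‑yl]‑5,6‑dihydro‑2H‑pyran‑2‑one
Conditions: Cu(MeCN)4PF6/DTBM‑SEGPHOS (5 mol %, antipode giving the 6R lactone), Barton's base (cat.), THF, −40 °C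
Reagents that add atoms: none
Why: Cu(I)‑catalysed direct asymmetric vinylogous aldol reaction, in which the α‑substituent blocks α‑attack, the chiral Cu dienolate adds through its γ‑carbon (C6) to one aldehyde face to set C7 (R), and the (Z)‑δ‑alkoxide lactonises in situ.

**Step 5**
Reactants: 9 dihydropyranone
Product: 10 ent‑14‑chloro‑11‑methoxy‑4α‑(pinacolboryl)‑19‑norpodocarpa‑8,11,13‑trien‑20,7α‑olide (4β‑CH3, 5β‑H, 10α‑C20, 7β‑H)
Conditions: Co(salen‑tBu,tBu) (10 mol %), 1‑fluoro‑2,4,6‑trimethylpyridinium triflate, (Me2SiH)2O, PhCF3–acetone, rt, 0.01 M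
Reagents that add atoms: none
Why: Proposed new method: Co–H transfers H• to the CH2 terminus of the alkenyl boronate, the tertiary α‑boryl radical adds 6‑endo to C5 of the unsaturated lactone anti to the C7 aryl group (sets C5; the slim planar Bpin, A ≈ 0.4, takes the axial α‑site at C4 and CH3 the equatorial one), and the electrophilic C10 α‑acyl radical then attacks the only free ortho carbon of the anisole (ortho to OMe, the other ortho site being blocked by Cl) on the face fixed by the lactone bridge (sets C10, trans‑A/B) before Co(III) rearomatises the ring; the closest known reactions are Co‑catalysed MHAT‑initiated radical polyene bicyclisations terminated on arenes (tolerant of electron‑poor central alkenes) and Fe‑MHAT Giese couplings of alkenyl boronates, and the bridged carnosol‑type closure is the untested element.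

**Step 6**
Reactants: 10 tertiary boronate; 11 bromochloromethane
Product: 14 ent‑14‑chloro‑19‑hydroxy‑11‑methoxypodocarpa‑8,11,13‑trien‑20,7α‑olide, via lithium (chloromethyl)boronate complex of 10 12 (not isolated), via C19‑homologated pinacol boronate 13 (not isolated)
Conditions: BrCH2Cl, n‑BuLi, Et2O, −78 °C→rt; then NaBO3·4H2O, THF–H2O, rt
Reagents that add atoms: sodium perborate [Na+].[Na+].O[B-]1(O)OO[B-](O)(O)OO1
Why: Matteson one‑carbon homologation followed by oxidation, where both the 1,2‑shift and the C–B oxidation go with retention, so the axial boron becomes the axial (α) C19 hydroxymethyl group (any 19,20‑lactone isomer formed by acyl shift converges in step 7).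

**Step 7**
Reactants: 14 hydroxy lactone
Product: 15 ent‑14‑chloro‑11‑methoxypodocarpa‑8,11,13‑triene‑7α,19,20‑triol
Conditions: LiAlH4, THF, 0 °C→reflux
Reagents that add atoms: none
Why: Hydride reduction of the bridged lactone brings C20 to the alcohol level required in the target and frees the benzylic C7 alcohol, while the aryl chloride and ether are inert.

**Step 8**
Reactants: 15 triol
Product: 16 ent‑14‑chloro‑19,20‑dihydroxy‑11‑methoxypodocarpa‑8,11,13‑trien‑7‑one
Conditions: MnO2 (excess), CH2Cl2, rt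
Reagents that add atoms: none
Why: MnO2 oxidises only the benzylic alcohol and leaves the two neopentyl primary alcohols untouched, and the temporary C7 stereocentre has by now done its work.

**Step 9**
Reactants: 16 aryl ketone; 17 2,3‑dibromopropene
Product: 19 8β‑(2‑bromoallyl)‑7α,20‑epoxy‑11‑methoxy‑ent‑podocarpa‑9(11),13‑diene‑7β,19‑diol, via tripotassium C7(8)‑dienolate/19,20‑dialkoxide 18 (not isolated)
Conditions: K, NH3(l)–THF, t‑BuOH (1 equiv), −78 °C; then 17, −78→−33 °C; aq. work‑up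
Reagents that add atoms: none
Why: Birch‑type reductive alkylation of an aryl ketone, in which C–Cl is reduced first, the ring takes up 2 e⁻ with protonation para (C12), and the flat C7–C8–C9 dienolate is allylated at C8 from the β‑face, anti to the axial α‑CH2O⁻ group on C10 (sets C8).

**Step 10**
Reactants: 19 dienol ether
Product: 20 8β‑(2‑bromoallyl)‑7α,20‑epoxy‑7β,19‑dihydroxy‑ent‑podocarp‑12‑en‑11‑one (9β‑H)
Conditions: 1 M HCl, THF, 40 °C
Reagents that add atoms: water O
Why: Enol‑ether hydrolysis and acid‑catalysed conjugation of the 13‑ene give the enone, and C9 (epimerisable α to C11=O) settles as 9β‑H, the only epimer in which ring C can span the axial C8–C14 and equatorial C9–C11 bonds.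

**Step 11**
Reactants: 20 enone
Product: 21 8β‑(2‑bromoallyl)‑7α,20‑epoxy‑ent‑podocarp‑12‑ene‑7β,11α,19‑triol
Conditions: NaBH4, CeCl3·7H2O, MeOH, −78→0 °C
Reagents that add atoms: none
Why: Luche 1,2‑reduction touches only the enone (C7 is masked as hemiketal), and hydride enters anti to the bulky axial C9–C10 bond while the bridge side is still open, giving the equatorial 11α‑alcohol (sets C11).

**Step 12**
Reactants: 21 vinyl bromide
Product: 22 7α,20‑epoxy‑ent‑kaur‑16‑ene‑7β,11α,19‑triol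
Conditions: n‑Bu3SnH (slow addition), AIBN (cat.), PhH, 80 °C
Reagents that add atoms: none
Why: 5‑exo‑trig cyclisation of the C16 vinyl radical onto C13 closes ring D and leaves the exocyclic methylene, and the two‑carbon bridge can only close on the β‑face from which C15 projects (sets C13).

**Step 13**
Reactants: 22 ent‑kaurene triol
Product: 23 7α,20‑epoxy‑7β,11α,15α,19‑tetrahydroxy‑ent‑kaur‑16‑en‑6‑one
Conditions: SeO2 (3 equiv), 1,4‑dioxane–H2O, 90 °C
Reagents that add atoms: selenium dioxide O=[Se]=O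
Why: One reagent performs two known SeO2 reactions, namely Riley oxidation of the only α‑CH2 (C6) of the 7‑ketone tautomer and ene/[2,3] allylic hydroxylation at C15 from the exo face, while saturated alcohols are inert.

**Step 14**
Reactants: 23 6‑oxo‑7‑hemiketal
Product: 25 11α,15α‑dihydroxy‑6,7‑seco‑ent‑kaur‑16‑ene‑6,19:7,20‑diolide, via 11α,15α,19‑trihydroxy‑6,7‑seco‑ent‑kaur‑16‑en‑7,20‑olid‑6‑oic acid 24 (not isolated)
Conditions: NaIO4, THF–H2O (pH 4–5), rt
Reagents that add atoms: none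
Why: Periodate α‑ketol cleavage of the C6(=O)–C7(OH)(OR) unit turns the hemiketal carbon directly into the 7,20‑δ‑lactone carbonyl and C6 into an acid that lactonises at once with the cis‑axial 19‑OH, and C5 (α to C6) can only hold the 5β‑H configuration that allows this cis‑fused γ‑lactone.

**Step 15**
Reactants: 25 15α‑alcohol
Product: 26 ludongnin A
Conditions: MnO2 (excess), CH2Cl2, rt
Reagents that add atoms: none
Why: MnO2 oxidises the allylic 15‑OH to the α‑methylene ketone and leaves the non‑allylic 11α‑OH and both lactones untouched.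

**Compound list**
1 | 5‑chloropent‑1‑yne | C#CCCCCl | starting material
2 | (5‑chloropent‑1‑en‑2‑yl)diisobutylalane | C=C(CCCCl)[Al](CC(C)C)CC(C)C | intermediate
3 | 2‑(5‑chloropent‑1‑en‑2‑yl) pinacol boronate | C=C(CCCCl)B1OC(C)(C)C(C)(C)O1 | intermediate
4 | 2‑(5‑iodopent‑1‑en‑2‑yl) pinacol boronate | C=C(CCCI)B1OC(C)(C)C(C)(C)O1 | intermediate
5 | methyl (E)‑but‑2‑enoate | C/C=C/C(=O)OC | starting material
6 | lithium dienolate of methyl crotonate | [Li+].C=CC=C([O-])OC | intermediate
7 | methyl 2‑ethenyl‑6‑(pinacolboryl)hept‑6‑enoate (racemic) | C=CC(CCCC(=C)B1OC(C)(C)C(C)(C)O1)C(=O)OC | intermediate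
8 | 2‑chloro‑5‑methoxybenzaldehyde | COc1ccc(Cl)c(C=O)c1 | starting material
9 | (6R)‑6‑aryl‑3‑alkyl‑5,6‑dihydropyran‑2‑one | O=C1O[C@@H](c2cc(OC)ccc2Cl)CC=C1CCCC(=C)B1OC(C)(C)C(C)(C)O1 | intermediate
10 | bridged tricyclic 20,7α‑olide, 4α‑Bpin | C[C@@]1(B2OC(C)(C)C(C)(C)O2)CCC[C@@]2(C(=O)O3)c4c(OC)ccc(Cl)c4[C@H]3C[C@H]12 | intermediate
11 | bromochloromethane | ClCBr | starting material
12 | lithium (chloromethyl)boronate complex of 10 | [Li+].C[C@@]1([B-]2(CCl)OC(C)(C)C(C)(C)O2)CCC[C@@]2(C(=O)O3)c4c(OC)ccc(Cl)c4[C@H]3C[C@H]12 | intermediate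
13 | C19‑homologated pinacol boronate | C[C@@]1(CB2OC(C)(C)C(C)(C)O2)CCC[C@@]2(C(=O)O3)c4c(OC)ccc(Cl)c4[C@H]3C[C@H]12 | intermediate
14 | 19‑hydroxy‑20,7α‑olide | C[C@@]1(CO)CCC[C@@]2(C(=O)O3)c4c(OC)ccc(Cl)c4[C@H]3C[C@H]12 | intermediate
15 | 7α,19,20‑triol | C[C@@]1(CO)CCC[C@@]2(CO)c3c(OC)ccc(Cl)c3[C@H](O)C[C@H]12 | intermediate
16 | 19,20‑dihydroxy‑7‑one | C[C@@]1(CO)CCC[C@@]2(CO)c3c(OC)ccc(Cl)c3C(=O)C[C@H]12 | intermediate
17 | 2,3‑dibromopropene | C=C(Br)CBr | starting material
18 | tripotassium dienolate/dialkoxide | [K+].[K+].[K+].C[C@@]1(C[O-])CCC[C@@]2(C[O-])C3=C(OC)CC=CC3=C([O-])C[C@H]12 | intermediate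
19 | 8β‑(2‑bromoallyl) dienol ether hemiketal | C[C@@]1(CO)CCC[C@@]2(CO3)C4=C(OC)CC=C[C@]4(CC(Br)=C)[C@@]3(O)C[C@H]12 | intermediate
20 | 12‑en‑11‑one hemiketal | C[C@@]1(CO)CCC[C@@]2(CO3)[C@@H]4C(=O)C=CC[C@]4(CC(Br)=C)[C@@]3(O)C[C@H]12 | intermediate
21 | 11α‑allylic alcohol | C[C@@]1(CO)CCC[C@@]2(CO3)[C@@H]4[C@H](O)C=CC[C@]4(CC(Br)=C)[C@@]3(O)C[C@H]12 | intermediate
22 | 7α,20‑epoxy‑ent‑kaur‑16‑ene‑7β,11α,19‑triol | C[C@@]1(CO)CCC[C@@]2(CO3)[C@@H]4[C@H](O)C[C@@H]5C[C@]4(CC5=C)[C@@]3(O)C[C@H]12 | intermediate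
23 | 6‑oxo‑15α‑hydroxy hemiketal | C[C@@]1(CO)CCC[C@@]2(CO3)[C@@H]4[C@H](O)C[C@@H]5C[C@]4([C@@H](O)C5=C)[C@@]3(O)C(=O)[C@H]12 | intermediate
24 | seco 7,20‑olid‑6‑oic acid | C=C1[C@H](O)[C@]23C[C@H]1C[C@@H](O)[C@H]2[C@@]1(CCC[C@@](C)(CO)[C@H]1C(=O)O)COC3=O | intermediate
25 | 15α‑hydroxy bis‑lactone | C=C1[C@H](O)[C@]23C[C@H]1C[C@@H](O)[C@H]2[C@@]1(CCC[C@@]2(C)COC(=O)[C@H]21)COC3=O | intermediate
26 | ludongnin A | C=C1C(=O)[C@]23C[C@H]1C[C@@H](O)[C@H]2[C@@]1(CCC[C@@]2(C)COC(=O)[C@H]21)COC3=O | target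

**Step count:** 15 steps in total. Longest linear sequence: 15 (from 1).

**The three steps most likely to fail**

Step 5 is the riskiest. The second closure must pass a strained bridged transition state, and the C4 selectivity and the attack at the hindered ortho position are unproven.
The fallback sets out from 9 and returns at 15. It gives up the lactone bridge while the C–C bonds are made.
- Reduce 9 with DIBAL‑H to the (Z)‑ene‑1,5‑diol F1 and silylate it to the bis‑TBS ether F2.
- Run the MHAT bicyclisation on this unbridged, electronically neutral triene, which is the directly precedented substrate class, to give the tricyclic boronate F3. The C7 silyl ether makes the product of wrong‑face attack a separable diastereomer, so enantiopurity is kept at the cost of yield.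
- Homologate and oxidise to the C19 alcohol F4, then remove both silyl groups with TBAF to reach triol 15.

Step 9 may suffer from over‑reduction of the ketone, O‑allylation of the alkoxides, or masking of the ketone.
The fallback sets out from 16 and returns at 20. It makes the C8–C15 bond by conjugate allylation instead of enolate alkylation.
- Reduce 16 with K/NH3/t‑BuOH, quench with a proton source, and hydrolyse and equilibrate with aqueous HCl to the tetrasubstituted 8‑ene‑7,11‑dione F5.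
- After in‑situ TMS protection of the diol, add (2‑bromoallyl)trimethylsilane/TiCl4 (Hosomi–Sakurai). Addition occurs at C8, which is β to C11=O and the less hindered terminus, anti to C20, and gives the saturated 8β‑(2‑bromoallyl)‑7,11‑dione hemiketal F6.
- Dehydrogenate C12–C13 with IBX to give enone 20.

Step 13 asks SeO2 to oxidise a hemiketal‑masked, hindered ketone and an alkene in one pot.
The fallback sets out from 22 and returns at 26. It uses the lower oxidation level at C6.
- Treat 22 with excess KHMDS and then a Davis oxaziridine to give the 6β‑hydroxy‑7‑hemiketal F7.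
- Cleave it with Pb(OAc)4 to the 7,20‑lactone 6,19‑lactol F8.
- Hydroxylate C15 with catalytic SeO2/TBHP to give the 15α‑hydroxy lactol F9.
- Oxidise the lactol and the allylic alcohol together with MnO2 to give ludongnin A 26.

**Further compounds**
F1 | step 5 | (Z)‑ene‑1,5‑diol from 9 | OC/C(CCCC(=C)B1OC(C)(C)C(C)(C)O1)=C\C[C@@H](O)c1cc(OC)ccc1Cl
F2 | step 5 | bis‑TBS ether of F1 | CC(C)(C)[Si](C)(C)OC/C(CCCC(=C)B1OC(C)(C)C(C)(C)O1)=C\C[C@@H](O[Si](C)(C)C(C)(C)C)c1cc(OC)ccc1Cl
F3 | step 5 | unbridged tricyclic 4α‑boronate, 7α,20‑bis‑OTBS | C[C@@]1(B2OC(C)(C)C(C)(C)O2)CCC[C@@]2(CO[Si](C)(C)C(C)(C)C)c3c(OC)ccc(Cl)c3[C@H](O[Si](C)(C)C(C)(C)C)C[C@H]12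
F4 | step 5 | 19‑alcohol, 7α,20‑bis‑OTBS | C[C@@]1(CO)CCC[C@@]2(CO[Si](C)(C)C(C)(C)C)c3c(OC)ccc(Cl)c3[C@H](O[Si](C)(C)C(C)(C)C)C[C@H]12
F5 | step 9 | 19,20‑dihydroxy‑ent‑podocarp‑8‑ene‑7,11‑dione | C[C@@]1(CO)CCC[C@@]2(CO)C3=C(CCCC3=O)C(=O)C[C@H]12
F6 | step 9 | saturated 8β‑(2‑bromoallyl)‑11‑one hemiketal | C[C@@]1(CO)CCC[C@@]2(CO3)[C@@H]4C(=O)CCC[C@]4(CC(Br)=C)[C@@]3(O)C[C@H]12
F7 | step 13 | 7α,20‑epoxy‑ent‑kaur‑16‑ene‑6β,7β,11α,19‑tetraol | C[C@@]1(CO)CCC[C@@]2(CO3)[C@@H]4[C@H](O)C[C@@H]5C[C@]4(CC5=C)[C@@]3(O)[C@@H](O)[C@H]12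
F8 | step 13 | 7,20‑lactone 6,19‑lactol | C=C1C[C@]23C[C@H]1C[C@@H](O)[C@H]2[C@@]1(CCC[C@@]2(C)COC(O)[C@H]21)COC3=O
F9 | step 13 | 15α‑hydroxy 7,20‑lactone 6,19‑lactol | C=C1[C@H](O)[C@]23C[C@H]1C[C@@H](O)[C@H]2[C@@]1(CCC[C@@]2(C)COC(O)[C@H]21)COC3=O
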